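Ring A is disconnected at its ether carbon C2, which sits between the ester-bearing C1 and the methoxy-bearing C3 and is treated as the former spiro carbon of a ring B benzofuran-3-one. The furanone oxygen survives as the diaryl ether link, and the furanone carbonyl ends as the ring B carboxylic acid once hydroxide fragments the derived spiro dienone. One Diels–Alder reaction of a 1,1-dimethoxy-3-silyloxy diene with the exocyclic alkene of that coumaranone forms C2–C3 and C1–C6 and closes ring A as a spiro 3-methoxy enone, which later steers chlorine to C4. The precursor is MOM-protected 4-hydroxy-6-methylcoumaranone carrying a (Z)-methoxycarbonylmethylene group at the furanone C2.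

Key step: step 8

Assumption: compounds 16 to 20 are racemic; their SMILES show one enantiomer of the stated relative configuration, and every stereocenter is erased before the achiral target.
Remark: at the exocyclic alkene of the dienophile the ring oxygen is through-conjugated with the ester (a vinylogous carbonate) and only cross-conjugated with the ketone; the regiochemical argument of step 8 is built on this.

Step 1
Reactants: 1 orcinol (5-methylbenzene-1,3-diol)
Product: 2 1,3-bis(methoxymethoxy)-5-methylbenzene
Conditions: MOMCl (2.4 equiv), i-Pr2NEt, CH2Cl2, 0 °C to rt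
Reagents that add atoms: chloromethyl methyl ether, `COCCl`
Why: Williamson-type O-alkylation of both phenols by the reactive α-chloro ether under amine base should give the bis-acetal, which protects the phenols and supplies two cooperating ortho-directing groups.

Step 2
Reactants: 2 1,3-bis(methoxymethoxy)-5-methylbenzene; 3 2-chloro-N-methoxy-N-methylacetamide
Product: 5 2-chloro-1-[2,6-bis(methoxymethoxy)-4-methylphenyl]ethan-1-one, via aryllithium 4 (not isolated)
Conditions: n-BuLi (1.1 equiv), THF, 0 °C; then 3, −78 to −20 °C; aq NH4Cl
Reagents that add atoms: n-butyllithium, `[Li]CCCC` (its lithium stays only in intermediate 4)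
Why: Directed ortho-metalation should occur at the carbon between the two coordinating acetal oxygens, and the aryllithium should add once to the Weinreb amide because the chelated tetrahedral adduct persists until the quench, giving the α-chloro ketone without over-addition.

Step 3
Reactants: 5 2-chloro-1-[2,6-bis(methoxymethoxy)-4-methylphenyl]ethan-1-one
Product: 7 4-hydroxy-6-methyl-1-benzofuran-3(2H)-one, via dihydroxy chloroketone 6 (not isolated)
Conditions: 3 M HCl, MeOH, 50 °C; then NaOAc (excess), MeOH, reflux
Reagents that add atoms: none
Why: Acid-catalysed acetal methanolysis should free both phenols, and acetate should then promote the standard coumaranone closure by intramolecular Williamson etherification (5-exo-tet SN2 of a phenoxide on the α-chloro ketone); the two phenols are equivalent, so only one product can form.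

Step 4
Reactants: 7 4-hydroxy-6-methyl-1-benzofuran-3(2H)-one
Product: 8 4-(methoxymethoxy)-6-methyl-1-benzofuran-3(2H)-one
Conditions: MOMCl (1.2 equiv), i-Pr2NEt (1.5 equiv), CH2Cl2, 0 °C
Reagents that add atoms: chloromethyl methyl ether, `COCCl`
Why: Williamson-type O-alkylation of the remaining phenol under mild amine base should restore an acetal that removes the acidic proton, which would otherwise quench the silyl ketene acetal diene, and that lasts until the final acid treatment.

Step 5
Reactants: 8 4-(methoxymethoxy)-6-methyl-1-benzofuran-3(2H)-one; 9 methyl glyoxylate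
Product: 11 methyl (Z)-2-[4-(methoxymethoxy)-6-methyl-3-oxo-1-benzofuran-2(3H)-ylidene]acetate, via aldol adduct 10 (not isolated)
Conditions: 9 (1.5 equiv, toluene solution), piperidine (10 mol %), AcOH (10 mol %), 4 Å MS, toluene, 50 °C
Reagents that add atoms: none
Why: Knoevenagel condensation of the active methylene C2 with the highly electrophilic aldehyde, followed by E1cB loss of water, should give the ene-dione, and reversible amine addition should equilibrate it to the Z isomer, in which the ester lies on the side of the ring oxygen and away from the ketone carbonyl.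

Step 6
Reactants: 12 1,1-dimethoxyethene; 13 acetyl chloride
Product: 14 4,4-dimethoxybut-3-en-2-one
Conditions: pyridine, Et2O, 0 °C to rt
Reagents that add atoms: none
Why: C-acylation of the nucleophilic β-carbon of the ketene acetal by the acid chloride, followed by loss of HCl to the base, should give the β,β-dimethoxy enone (acylation of a ketene acetal).

Step 7
Reactants: 14 4,4-dimethoxybut-3-en-2-one
Product: 15 1,1-dimethoxy-3-(trimethylsilyloxy)buta-1,3-diene
Conditions: TMSCl, Et3N, ZnCl2 (cat.), toluene, 40 °C; distilled
Reagents that add atoms: chlorotrimethylsilane, `C[Si](C)(C)Cl`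
Why: Soft enolisation and O-silylation toward the only enolisable position, the methyl group, is the standard preparation of 1-alkoxy-3-silyloxy dienes and should give the cross-conjugated 2-silyloxy diene.

Step 8
Reactants: 11 methyl (Z)-2-[4-(methoxymethoxy)-6-methyl-3-oxo-1-benzofuran-2(3H)-ylidene]acetate; 15 1,1-dimethoxy-3-(trimethylsilyloxy)buta-1,3-diene
Product: 17 racemic methyl 2'-methoxy-4-(methoxymethoxy)-6-methyl-3,4'-dioxo-3H-spiro[1-benzofuran-2,1'-cyclohex[2]ene]-6'-carboxylate (ester cis to the ring oxygen), via silyl enol ether cycloadduct 16 (not isolated)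
Conditions: 15 (2 equiv), toluene, 60 °C; then 0.1 M HCl, THF, 0 °C
Reagents that add atoms: none
Why: The electron-rich diene (largest HOMO coefficient on its CH2 terminus) and the doubly activated exocyclic alkene should combine in a normal-demand, strongly asynchronous (4+2) cycloaddition in which the C1–C6 bond (exocyclic CH to diene CH2) runs ahead of the C2–C3 bond (spiro carbon to acetal carbon), after which cold dilute acid hydrolyses the silyl enol ether and expels one methanol to leave the 3-methoxy enone. The closest known reaction type is the Diels–Alder addition of 1,1-dialkoxy-3-silyloxybutadienes to 2-alkylidene benzofuran-3-ones, which gives spiro 2'-methoxy cyclohexenones. Ring A closes as a six-membered carbocycle by intermolecular (4+2) cycloaddition, both bonds forming suprafacially on the alkene, which makes C2 the spiro centre. The two new stereocenters (C1 and C2 of ring A) arise as a racemate whose relative configuration, ester cis to the ring oxygen, is dictated by the Z geometry of 11 through suprafacial addition, and neither survives to the target. The selectivity required is regiochemical: attack at the exocyclic carbon develops aromatic benzofuran-3-olate character, the ester is weakened as an acceptor by through-conjugation with the ring oxygen, and the CH2 terminus meets the less hindered CH carbon instead of the fully substituted C2, so the ring ketone should direct. The MOM acetal, the methyl ester and the aryl ketone should be inert to the diene and to brief cold dilute acid.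

Step 9
Reactants: 17 racemic methyl 2'-methoxy-4-(methoxymethoxy)-6-methyl-3,4'-dioxo-3H-spiro[1-benzofuran-2,1'-cyclohex[2]ene]-6'-carboxylate
Product: 18 racemic methyl 3'-chloro-2'-methoxy-4-(methoxymethoxy)-6-methyl-3,4'-dioxo-3H-spiro[1-benzofuran-2,1'-cyclohex[2]ene]-6'-carboxylate
Conditions: NCS (1.05 equiv), CH2Cl2, 0 °C to rt, dark
Reagents that add atoms: N-chlorosuccinimide, `O=C1CCC(=O)N1Cl`
Why: Electrophilic α-chlorination of a vinylogous ester should place chlorine on C3' (C4 of ring A), the only enol-ether-type carbon of the β-methoxy enone, while ring B, whose oxygen lone pairs are engaged by the ortho ketone, should react far more slowly with NCS in the absence of acid.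

Step 10
Reactants: 18 racemic methyl 3'-chloro-2'-methoxy-4-(methoxymethoxy)-6-methyl-3,4'-dioxo-3H-spiro[1-benzofuran-2,1'-cyclohex[2]ene]-6'-carboxylate
Product: 20 racemic methyl 3'-chloro-2'-methoxy-4-(methoxymethoxy)-6-methyl-3,4'-dioxo-3H-spiro[1-benzofuran-2,1'-cyclohexa[2,5]diene]-6'-carboxylate, via silyl dienol ether 19 (not isolated)
Conditions: TMSOTf, Et3N, CH2Cl2, −78 to 0 °C; then Pd(OAc)2 (1.1 equiv), MeCN, rt
Reagents that add atoms: trimethylsilyl trifluoromethanesulfonate, `C[Si](C)(C)OS(=O)(=O)C(F)(F)F` (its silyl group stays only in intermediate 19)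
Why: Soft enolisation can go only toward C5' because C3' carries chlorine and no hydrogen, and Saegusa–Ito oxidation of the silyl dienol ether (palladium enolate, then β-hydride elimination of the C6' hydrogen) should give the cross-conjugated dienone, removing the C6' stereocenter and leaving only the racemic spiro carbon.

Step 11
Reactants: 20 racemic methyl 3'-chloro-2'-methoxy-4-(methoxymethoxy)-6-methyl-3,4'-dioxo-3H-spiro[1-benzofuran-2,1'-cyclohexa[2,5]diene]-6'-carboxylate
Product: 22 2-[3-chloro-4-hydroxy-2-methoxy-6-(methoxycarbonyl)phenoxy]-6-hydroxy-4-methylbenzoic acid (target), via MOM-protected diaryl ether acid 21 (not isolated)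
Conditions: LiOH (2.5 equiv), THF/H2O, 0 °C; then 3 M HCl to pH 1, 40 °C
Reagents that add atoms: lithium hydroxide, `[Li+].[OH-]`
Why: Hydroxide should add to the non-enolisable furanone ketone and the adduct should fragment in retro-Claisen fashion at the bond to the spiro carbon, because ring A departs as an aromatic phenoxide (the known hydrolytic opening of grisadienediones to diaryl ether acids, which also erases the last stereocenter), while the hindered methyl ester on the resulting phenolate ring should resist saponification at 0 °C and the following aqueous acid should hydrolyse only the MOM acetal.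

Compound list
1 | orcinol (5-methylbenzene-1,3-diol) | `Cc1cc(O)cc(O)c1` | starting material
2 | 1,3-bis(methoxymethoxy)-5-methylbenzene | `COCOc1cc(C)cc(OCOC)c1` | intermediate
3 | 2-chloro-N-methoxy-N-methylacetamide | `ClCC(=O)N(C)OC` | starting material
4 | [2,6-bis(methoxymethoxy)-4-methylphenyl]lithium | `[Li]c1c(OCOC)cc(C)cc1OCOC` | intermediate (not isolated)
5 | 2-chloro-1-[2,6-bis(methoxymethoxy)-4-methylphenyl]ethan-1-one | `COCOc1cc(C)cc(OCOC)c1C(=O)CCl` | intermediate
6 | 2-chloro-1-(2,6-dihydroxy-4-methylphenyl)ethan-1-one | `Cc1cc(O)c(C(=O)CCl)c(O)c1` | intermediate (not isolated)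
7 | 4-hydroxy-6-methyl-1-benzofuran-3(2H)-one | `Cc1cc(O)c2C(=O)COc2c1` | intermediate
8 | 4-(methoxymethoxy)-6-methyl-1-benzofuran-3(2H)-one | `COCOc1cc(C)cc2OCC(=O)c12` | intermediate
9 | methyl glyoxylate | `COC(=O)C=O` | starting material
10 | methyl 2-hydroxy-2-[4-(methoxymethoxy)-6-methyl-3-oxo-2,3-dihydro-1-benzofuran-2-yl]acetate (mixture of diastereomers) | `COC(=O)C(O)C1Oc2cc(C)cc(OCOC)c2C1=O` | intermediate (not isolated)
11 | methyl (Z)-2-[4-(methoxymethoxy)-6-methyl-3-oxo-1-benzofuran-2(3H)-ylidene]acetate | `COC(=O)/C=C1\Oc2cc(C)cc(OCOC)c2C1=O` | intermediate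
12 | 1,1-dimethoxyethene | `C=C(OC)OC` | starting material
13 | acetyl chloride | `CC(=O)Cl` | starting material
14 | 4,4-dimethoxybut-3-en-2-one | `CC(=O)C=C(OC)OC` | intermediate
15 | 1,1-dimethoxy-3-(trimethylsilyloxy)buta-1,3-diene | `C=C(O[Si](C)(C)C)C=C(OC)OC` | intermediate
16 | racemic methyl 2',2'-dimethoxy-4-(methoxymethoxy)-6-methyl-3-oxo-4'-(trimethylsilyloxy)-3H-spiro[1-benzofuran-2,1'-cyclohex[3]ene]-6'-carboxylate, ester cis to the ring oxygen | `COC(=O)[C@@H]1CC(O[Si](C)(C)C)=CC(OC)(OC)[C@]12Oc3cc(C)cc(OCOC)c3C2=O` | intermediate (not isolated)
17 | racemic methyl 2'-methoxy-4-(methoxymethoxy)-6-methyl-3,4'-dioxo-3H-spiro[1-benzofuran-2,1'-cyclohex[2]ene]-6'-carboxylate, ester cis to the ring oxygen | `COC(=O)[C@@H]1CC(=O)C=C(OC)[C@]12Oc3cc(C)cc(OCOC)c3C2=O` | intermediate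
18 | racemic methyl 3'-chloro-2'-methoxy-4-(methoxymethoxy)-6-methyl-3,4'-dioxo-3H-spiro[1-benzofuran-2,1'-cyclohex[2]ene]-6'-carboxylate, ester cis to the ring oxygen | `COC(=O)[C@@H]1CC(=O)C(Cl)=C(OC)[C@]12Oc3cc(C)cc(OCOC)c3C2=O` | intermediate
19 | racemic methyl 3'-chloro-2'-methoxy-4-(methoxymethoxy)-6-methyl-3-oxo-4'-(trimethylsilyloxy)-3H-spiro[1-benzofuran-2,1'-cyclohexa[2,4]diene]-6'-carboxylate, ester cis to the ring oxygen | `COC(=O)[C@@H]1C=C(O[Si](C)(C)C)C(Cl)=C(OC)[C@]12Oc3cc(C)cc(OCOC)c3C2=O` | intermediate (not isolated)
20 | racemic methyl 3'-chloro-2'-methoxy-4-(methoxymethoxy)-6-methyl-3,4'-dioxo-3H-spiro[1-benzofuran-2,1'-cyclohexa[2,5]diene]-6'-carboxylate | `COC(=O)C1=CC(=O)C(Cl)=C(OC)[C@]12Oc3cc(C)cc(OCOC)c3C2=O` | intermediate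
21 | 2-[3-chloro-4-hydroxy-2-methoxy-6-(methoxycarbonyl)phenoxy]-6-(methoxymethoxy)-4-methylbenzoic acid | `COC(=O)c1cc(O)c(Cl)c(OC)c1Oc1cc(C)cc(OCOC)c1C(=O)O` | intermediate (not isolated)
22 | 2-[3-chloro-4-hydroxy-2-methoxy-6-(methoxycarbonyl)phenoxy]-6-hydroxy-4-methylbenzoic acid | `COC(=O)c1cc(O)c(Cl)c(OC)c1Oc1cc(C)cc(O)c1C(=O)O` | target

Total step count: 11. Longest linear sequence: 9 steps (steps 1 to 5 and 8 to 11 from orcinol); the diene branch (steps 6 and 7) joins at step 8.

Steps most likely to fail

Step 8. The cycloaddition may proceed with the reversed orientation (the CH2 terminus bonding to the spiro-destined carbon under ester control), or the diene may be lost to protodesilylation and oligomerisation before it reacts. The fallback makes the same two bonds one at a time under thermodynamic control and sets out from 11 and 14. LiN(SiMe3)2 in THF at −78 °C should convert 14 into lithium 4,4-dimethoxybuta-1,3-dien-2-olate F1. Its reversible Michael addition to 11 should settle on the exocyclic carbon, because only that mode releases the aromatic benzofuran-3-olate. After NH4Cl quench this should give methyl 6,6-dimethoxy-2-[4-(methoxymethoxy)-6-methyl-3-oxo-2,3-dihydro-1-benzofuran-2-yl]-4-oxohex-5-enoate F2. DBU in MeCN at rt should then close ring A by intramolecular conjugate addition of the furanone C2 to the ketene acetal carbon with loss of methanol (6-endo-trig addition–elimination). The fallback returns to the route at 17.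

Step 5. The ene-dione product is a strong Michael acceptor and may be consumed by conjugate addition of unreacted coumaranone enolate or of the amine catalyst, and methyl glyoxylate may oligomerise instead of condensing. The fallback sets out from 8. Aldol condensation with glyoxylic acid monohydrate (K2CO3, degassed MeOH/H2O, rt) forms the product as its carboxylate, which is a poor acceptor and should resist over-addition. Careful acidification to pH 3 at 0 °C should give (Z)-2-[4-(methoxymethoxy)-6-methyl-3-oxo-1-benzofuran-2(3H)-ylidene]acetic acid F3. O-Alkylation of the carboxylate with MeI and KHCO3 in DMF at rt returns to the route at 11.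

Step 10. The MOM acetal may be cleaved by the silyl triflate during enolisation, or the silyl dienol ether may protodesilylate faster than it is palladated. The fallback sets out from 18 and avoids any silyl enol ether: direct dehydrogenation of the 1,4-dicarbonyl unit (C4' ketone and C6' ester) with SeO2 in t-BuOH containing a little AcOH at reflux, a known way to convert 2'-methoxy spiro cyclohexenones of this class into the cross-conjugated dienones. It returns to the route at 20 and makes no new compound.

Further compounds
F1 | step 8 | lithium 4,4-dimethoxybuta-1,3-dien-2-olate | `[Li]OC(=C)C=C(OC)OC`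
F2 | step 8 | methyl 6,6-dimethoxy-2-[4-(methoxymethoxy)-6-methyl-3-oxo-2,3-dihydro-1-benzofuran-2-yl]-4-oxohex-5-enoate (mixture of diastereomers) | `COC(=O)C(CC(=O)C=C(OC)OC)C1Oc2cc(C)cc(OCOC)c2C1=O`
F3 | step 5 | (Z)-2-[4-(methoxymethoxy)-6-methyl-3-oxo-1-benzofuran-2(3H)-ylidene]acetic acid | `OC(=O)/C=C1\Oc2cc(C)cc(OCOC)c2C1=O`
F0 | step 10 | none | none
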